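The route rests on disconnecting the C3–C4 bond of pyranone ring C, between the C4 carbonyl carbon on ring A and the C3 methine that carries ring B. In the key step a diazo carbon (future C3), released at low temperature from a sulfonylhydrazone, adds to an ortho-formyl group (future C4) held by a chiral boron Lewis acid, and the formyl hydrogen migrates to C3 as N2 leaves. One operation thus closes ring C, creates the C4 ketone and sets C3, the only stereocentre. It exploits the single hydrogen on C3 next to the C4 carbonyl. The precursor is an open aryl ether joining a ring A salicylaldehyde to a ring B ketone sulfonylhydrazone.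

Key step: step 9

Numbering: isoflavanone numbering is used (O1, C2, C3, C4, C4a, C5–C8, C8a; ring A = benzo ring, ring B = 3-aryl ring, ring C = pyranone ring). The target is the (3R) enantiomer.

Assumption: the route is written for the enantiomer of the oxazaborolidinium catalyst that leaves the re face of the bound formyl group open, which in the chair-like closure described in step 9 leads to (3R). The C=N geometry of the sulfonylhydrazones is not defined and is of no consequence.

Step 1
Reactants: 1 2,4,6-trihydroxybenzaldehyde; 2 chloromethyl methyl ether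
Product: 3 2-hydroxy-4,6-bis(methoxymethoxy)benzaldehyde
Conditions: MOMCl (2.2 equiv), i-Pr2NEt, CH2Cl2, 0 °C to rt
Reagents that add atoms: chloromethyl methyl ether, COCCl
Why: Williamson-type MOM protection in which the 4-OH and one ortho OH react while the second ortho OH stays free because it is held in a hydrogen bond to the formyl group.

Step 2
Reactants: 3 2-hydroxy-4,6-bis(methoxymethoxy)benzaldehyde; 4 1-bromo-3-methylbut-2-ene (prenyl bromide)
Product: 5 2,4-bis(methoxymethoxy)-6-[(3-methylbut-2-en-1-yl)oxy]benzaldehyde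
Conditions: K2CO3, DMF, rt to 50 °C
Reagents that add atoms: prenyl bromide, CC(C)=CCBr
Why: Williamson ether synthesis in which the remaining hydrogen-bonded phenol is alkylated by the reactive allylic bromide under carbonate in a dipolar aprotic solvent.

Step 3
Reactants: 5 2,4-bis(methoxymethoxy)-6-[(3-methylbut-2-en-1-yl)oxy]benzaldehyde
Product: 8 6-hydroxy-2,4-bis(methoxymethoxy)-3-(3-methylbut-2-en-1-yl)benzaldehyde, via ortho-dienone 6 (not isolated), via para-dienone 7 (not isolated)
Conditions: PhNEt2, 200 °C, sealed tube, Ar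
Reagents that add atoms: none
Why: Tandem aromatic Claisen/Cope rearrangement (para-Claisen) in which the first [3,3] shift gives dienone 6 with a crowded 1,1-dimethylallyl group, the second [3,3] shift moves it as a normal prenyl group to the carbon para to oxygen between the two MOM ethers (7), and tautomerisation returns the phenol, so that the prenyl group sits on the future C6 and the free OH is the future O1.

Step 4
Reactants: 9 4-bromophenol; 4 1-bromo-3-methylbut-2-ene (prenyl bromide)
Product: 10 4-bromo-2-(3-methylbut-2-en-1-yl)phenol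
Conditions: NaH, toluene, 0 °C; then prenyl bromide, rt
Reagents that add atoms: prenyl bromide, CC(C)=CCBr
Why: ortho-C-alkylation of a sodium phenoxide in a non-polar solvent, where the tight ion pair shields oxygen and directs the allylic bromide to the ortho carbon, the para position being blocked by bromine.

Step 5
Reactants: 10 4-bromo-2-(3-methylbut-2-en-1-yl)phenol; 2 chloromethyl methyl ether
Product: 11 4-bromo-1-(methoxymethoxy)-2-(3-methylbut-2-en-1-yl)benzene
Conditions: NaH, THF, 0 °C; then MOMCl, rt
Reagents that add atoms: chloromethyl methyl ether, COCCl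
Why: Williamson-type MOM protection of the phenoxide, which masks the acidic OH before the organomagnesium step.

Step 6
Reactants: 11 4-bromo-1-(methoxymethoxy)-2-(3-methylbut-2-en-1-yl)benzene; 12 2-chloro-N-methoxy-N-methylacetamide
Product: 15 2-chloro-1-[4-(methoxymethoxy)-3-(3-methylbut-2-en-1-yl)phenyl]ethan-1-one, via arylmagnesium bromide 13 (not isolated), via magnesium hemiaminal 14 (not isolated)
Conditions: Mg, THF, reflux; then 12, 0 °C; aq. NH4Cl
Reagents that add atoms: 2-chloro-N-methoxy-N-methylacetamide, CON(C)C(=O)CCl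
Why: Grignard formation followed by acylation with an N-methoxy-N-methylamide, in which the chelated tetrahedral adduct 14 does not collapse until work-up, so the α-chloro ketone forms without over-addition.

Step 7
Reactants: 15 2-chloro-1-[4-(methoxymethoxy)-3-(3-methylbut-2-en-1-yl)phenyl]ethan-1-one; 16 2-(trifluoromethyl)benzenesulfonohydrazide
Product: 17 N'-{2-chloro-1-[4-(methoxymethoxy)-3-(3-methylbut-2-en-1-yl)phenyl]ethylidene}-2-(trifluoromethyl)benzenesulfonohydrazide
Conditions: EtOH/THF, 0 °C to rt, no base
Reagents that add atoms: 2-(trifluoromethyl)benzenesulfonohydrazide, NNS(=O)(=O)c1ccccc1C(F)(F)F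
Why: Hydrazone condensation of the ketone with the sulfonyl hydrazide under neutral conditions, which is faster than displacement of the chloride.

Step 8
Reactants: 8 6-hydroxy-2,4-bis(methoxymethoxy)-3-(3-methylbut-2-en-1-yl)benzaldehyde; 17 N'-{2-chloro-1-[4-(methoxymethoxy)-3-(3-methylbut-2-en-1-yl)phenyl]ethylidene}-2-(trifluoromethyl)benzenesulfonohydrazide
Product: 19 N'-{2-[2-formyl-3,5-bis(methoxymethoxy)-4-(3-methylbut-2-en-1-yl)phenoxy]-1-[4-(methoxymethoxy)-3-(3-methylbut-2-en-1-yl)phenyl]ethylidene}-2-(trifluoromethyl)benzenesulfonohydrazide, via azoalkene 18 (not isolated)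
Conditions: Na2CO3 (1.5 equiv), CH2Cl2, 0 °C, slow addition of 17 to 8
Reagents that add atoms: none
Why: Base-induced 1,4-elimination of HCl gives azoalkene 18, to which the phenoxide of 8 adds in a conjugate (Michael-type) fashion at the CH2 terminus, giving the aryl ether with the sulfonylhydrazone already in place and the formyl group untouched.

Step 9
Reactants: 19 N'-{2-[2-formyl-3,5-bis(methoxymethoxy)-4-(3-methylbut-2-en-1-yl)phenoxy]-1-[4-(methoxymethoxy)-3-(3-methylbut-2-en-1-yl)phenyl]ethylidene}-2-(trifluoromethyl)benzenesulfonohydrazide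
Product: 21 (3R)-5,7-bis(methoxymethoxy)-3-[4-(methoxymethoxy)-3-(3-methylbut-2-en-1-yl)phenyl]-6-(3-methylbut-2-en-1-yl)-2,3-dihydro-4H-chromen-4-one, via diazo aldehyde 20 (not isolated)
Conditions: NaH (1.2 equiv), CH2Cl2, −40 °C; cold filtration under Ar; then oxazaborolidinium triflimide [from the B-(o-tolyl)oxazaborolidine of α,α-diphenylprolinol and Tf2NH] (20 mol%, the enantiomer that delivers the (3R)-ketone), toluene/CH2Cl2, −78 to −40 °C
Reagents that add atoms: none
Why: Proposed new method: the anion of sulfonylhydrazone 19 loses sulfinate at low temperature (Bamford–Stevens fragmentation) to give aryl alkyl diazo compound 20, whose nucleophilic diazo carbon (future C3) adds to the formyl carbon (future C4) bound to the chiral boron Lewis acid, after which the former formyl hydrogen shifts from C4 to C3 as N2 leaves, so that the C4 ketone and the C3–H stereocentre arise together. The closest known reaction types are the oxazaborolidinium-catalysed enantioselective formal insertion of aryldiazoalkanes into the formyl C–H bond of aromatic aldehydes, which gives acyclic α-aryl ketones, and the base-mediated metal-free coupling of sulfonylhydrazones with aldehydes; an enantioselective ring-closing version is not described. Ring C closes in the 6-exo-trig mode (attack of C3 on the exocyclic C=O of the formyl group) through a chair-like arrangement with ring B equatorial and the N2 group axial on C3. C3 is controlled by the catalyst, which leaves one face of the bound formyl group open, together with the chair, in which only the adduct with H on C4 anti-periplanar to N2 can undergo the hydride shift, and this shift proceeds with inversion at C3. The step needs hydride migration in preference to migration of the ring A carbon C4a (ring contraction) and to epoxide closure, and it needs a slow uncatalysed background reaction; the first is secured because the endocyclic C4–C4a bond is gauche to the axial N2 and the oxygen is tied to boron, the second because the doubly ortho-oxygenated, electron-rich formyl group is a poor electrophile without the Lewis acid. The ketone forms under non-basic conditions at low temperature, so the epimerisable C3 centre should be retained.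

Step 10
Reactants: 21 (3R)-5,7-bis(methoxymethoxy)-3-[4-(methoxymethoxy)-3-(3-methylbut-2-en-1-yl)phenyl]-6-(3-methylbut-2-en-1-yl)-2,3-dihydro-4H-chromen-4-one
Product: 22 (3R)-5,7-dihydroxy-3-[4-hydroxy-3-(3-methylbut-2-en-1-yl)phenyl]-6-(3-methylbut-2-en-1-yl)-2,3-dihydro-4H-chromen-4-one
Conditions: ZnBr2, n-PrSH, CH2Cl2, 0 °C, short reaction time; aq. NaH2PO4 work-up
Reagents that add atoms: none
Why: Lewis acid/thiol cleavage of the three MOM acetals (transacetalisation to the thiol) is fast at 0 °C and non-basic, so the C3 centre and both prenyl groups should survive.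

Compound list
1 | 2,4,6-trihydroxybenzaldehyde | O=Cc1c(O)cc(O)cc1O | starting material
2 | chloromethyl methyl ether (MOMCl) | COCCl | starting material
3 | 2-hydroxy-4,6-bis(methoxymethoxy)benzaldehyde | O=Cc1c(O)cc(OCOC)cc1OCOC | intermediate
4 | 1-bromo-3-methylbut-2-ene (prenyl bromide) | CC(C)=CCBr | starting material
5 | 2,4-bis(methoxymethoxy)-6-[(3-methylbut-2-en-1-yl)oxy]benzaldehyde | O=Cc1c(OCC=C(C)C)cc(OCOC)cc1OCOC | intermediate
6 | 2,4-bis(methoxymethoxy)-5-(2-methylbut-3-en-2-yl)-6-oxocyclohexa-1,3-diene-1-carbaldehyde (ortho-dienone, racemic) | O=CC1=C(OCOC)C=C(OCOC)C(C(C)(C)C=C)C1=O | intermediate (not isolated)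
7 | 2,4-bis(methoxymethoxy)-3-(3-methylbut-2-en-1-yl)-6-oxocyclohexa-1,4-diene-1-carbaldehyde (para-dienone, racemic) | O=CC1=C(OCOC)C(CC=C(C)C)C(OCOC)=CC1=O | intermediate (not isolated)
8 | 6-hydroxy-2,4-bis(methoxymethoxy)-3-(3-methylbut-2-en-1-yl)benzaldehyde | O=Cc1c(O)cc(OCOC)c(CC=C(C)C)c1OCOC | intermediate
9 | 4-bromophenol | Oc1ccc(Br)cc1 | starting material
10 | 4-bromo-2-(3-methylbut-2-en-1-yl)phenol | CC(C)=CCc1cc(Br)ccc1O | intermediate
11 | 4-bromo-1-(methoxymethoxy)-2-(3-methylbut-2-en-1-yl)benzene | CC(C)=CCc1cc(Br)ccc1OCOC | intermediate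
12 | 2-chloro-N-methoxy-N-methylacetamide | CON(C)C(=O)CCl | starting material
13 | [4-(methoxymethoxy)-3-(3-methylbut-2-en-1-yl)phenyl]magnesium bromide | CC(C)=CCc1cc([Mg]Br)ccc1OCOC | intermediate (not isolated)
14 | bromomagnesium 2-chloro-1-[methoxy(methyl)amino]-1-[4-(methoxymethoxy)-3-(3-methylbut-2-en-1-yl)phenyl]ethan-1-olate | CC(C)=CCc1cc(C(CCl)(O[Mg]Br)N(C)OC)ccc1OCOC | intermediate (not isolated)
15 | 2-chloro-1-[4-(methoxymethoxy)-3-(3-methylbut-2-en-1-yl)phenyl]ethan-1-one | CC(C)=CCc1cc(C(=O)CCl)ccc1OCOC | intermediate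
16 | 2-(trifluoromethyl)benzenesulfonohydrazide | NNS(=O)(=O)c1ccccc1C(F)(F)F | starting material
17 | N'-{2-chloro-1-[4-(methoxymethoxy)-3-(3-methylbut-2-en-1-yl)phenyl]ethylidene}-2-(trifluoromethyl)benzenesulfonohydrazide | CC(C)=CCc1cc(C(CCl)=NNS(=O)(=O)c2ccccc2C(F)(F)F)ccc1OCOC | intermediate
18 | 1-{1-[4-(methoxymethoxy)-3-(3-methylbut-2-en-1-yl)phenyl]ethenyl}-2-{[2-(trifluoromethyl)phenyl]sulfonyl}diazene (azoalkene) | C=C(N=NS(=O)(=O)c1ccccc1C(F)(F)F)c1ccc(OCOC)c(CC=C(C)C)c1 | intermediate (not isolated)
19 | N'-{2-[2-formyl-3,5-bis(methoxymethoxy)-4-(3-methylbut-2-en-1-yl)phenoxy]-1-[4-(methoxymethoxy)-3-(3-methylbut-2-en-1-yl)phenyl]ethylidene}-2-(trifluoromethyl)benzenesulfonohydrazide | O=Cc1c(OCC(=NNS(=O)(=O)c2ccccc2C(F)(F)F)c2ccc(OCOC)c(CC=C(C)C)c2)cc(OCOC)c(CC=C(C)C)c1OCOC | intermediate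
20 | 6-{2-diazo-2-[4-(methoxymethoxy)-3-(3-methylbut-2-en-1-yl)phenyl]ethoxy}-2,4-bis(methoxymethoxy)-3-(3-methylbut-2-en-1-yl)benzaldehyde | O=Cc1c(OCC(=[N+]=[N-])c2ccc(OCOC)c(CC=C(C)C)c2)cc(OCOC)c(CC=C(C)C)c1OCOC | intermediate (not isolated)
21 | (3R)-5,7-bis(methoxymethoxy)-3-[4-(methoxymethoxy)-3-(3-methylbut-2-en-1-yl)phenyl]-6-(3-methylbut-2-en-1-yl)-2,3-dihydro-4H-chromen-4-one | CC(C)=CCc1cc([C@@H]2COc3cc(OCOC)c(CC=C(C)C)c(OCOC)c3C2=O)ccc1OCOC | intermediate
22 | (3R)-5,7-dihydroxy-3-[4-hydroxy-3-(3-methylbut-2-en-1-yl)phenyl]-6-(3-methylbut-2-en-1-yl)-2,3-dihydro-4H-chromen-4-one | CC(C)=CCc1cc([C@@H]2COc3cc(O)c(CC=C(C)C)c(O)c3C2=O)ccc1O | target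

Total step count: 10 steps.
Longest linear sequence: 7 steps (steps 4, 5, 6, 7, 8, 9, 10, from 4-bromophenol); the ring A branch (steps 1–3) joins at step 8.

Steps most likely to fail

1. Step 9 (Proposed new method). Enantiocontrol may be lost through an uncatalysed background cyclisation. The diazo compound may also decompose on the Lewis acid, by cation formation and elimination to the enol ether, before it adds to the formyl group. The fallback uses known chemistry, sets out from 19 and comes back at 21. Heating 19 with Cs2CO3 in 1,4-dioxane at 60 °C should release the diazo compound and close ring C through the same C3–C4 bond without a catalyst, giving the racemic tris(methoxymethyl) isoflavanone F1. Asymmetric transfer hydrogenation under dynamic kinetic resolution (RuCl(p-cymene)[(R,R)-TsDPEN], HCO2H/Et3N, EtOAc, 40 °C), in which C3 equilibrates through the enol while one enantiomer is reduced, should give the cis-(3R,4R)-isoflavan-4-ol F2. Oxidation of F2 with Dess–Martin periodinane (CH2Cl2, 0 °C) should return the ketone as 21 with C3 intact.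

2. Step 8. The hydrazone anion formed in the conjugate addition may lose sulfinate prematurely under the basic coupling conditions, and the azoalkene may self-condense instead of being trapped by the hindered, hydrogen-bonded phenoxide. The fallback sets out from 8 and comes back at 19, masking the formyl group at the alcohol level so that the ether is made by ordinary SN2 alkylation and the hydrazone is formed when no aldehyde is present. Reduction of 8 (NaBH4, MeOH/THF, 0 °C) should give the benzylic alcohol 2-(hydroxymethyl)-3,5-bis(methoxymethoxy)-4-(3-methylbut-2-en-1-yl)phenol F3. Alkylation of its phenolic OH with chloro ketone 15 (K2CO3, acetone, rt) should give the keto alcohol F4. Condensation with hydrazide 16 (EtOH, rt) should give the hydroxy sulfonylhydrazone F5. Oxidation of the electron-rich benzylic alcohol with MnO2 (CH2Cl2, rt) should then give 19.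

3. Step 10. The configuration at C3 may erode through acid-promoted enolisation during acetal cleavage, and a prenyl group may cyclise onto its neighbouring phenol. The fallback sets out from 21 and comes back at 22, moving the stereo-defining event behind the deprotection. Cleavage of the MOM groups with HCl in MeOH (40 °C) should give the triol as the racemic or partly racemised isoflavanone F6. Exhaustive silylation (TMSOTf, Et3N, CH2Cl2, 0 °C) should give the tetrakis(trimethylsilyl) enol ether F7. Catalytic enantioselective protonation of this silyl enol ether (BINOL-derived chiral N-triflyl thiophosphoramide, phenol as stoichiometric proton source, toluene, rt) should give the (3R)-tris(trimethylsilyl) ether F8. Mild desilylation (KHF2, MeOH, 0 °C) should then give 22.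

Further compounds
F1 | step 9 | 5,7-bis(methoxymethoxy)-3-[4-(methoxymethoxy)-3-(3-methylbut-2-en-1-yl)phenyl]-6-(3-methylbut-2-en-1-yl)-2,3-dihydro-4H-chromen-4-one (racemic) | CC(C)=CCc1cc(C2COc3cc(OCOC)c(CC=C(C)C)c(OCOC)c3C2=O)ccc1OCOC
F2 | step 9 | (3R,4R)-5,7-bis(methoxymethoxy)-3-[4-(methoxymethoxy)-3-(3-methylbut-2-en-1-yl)phenyl]-6-(3-methylbut-2-en-1-yl)-3,4-dihydro-2H-chromen-4-ol (cis) | CC(C)=CCc1cc([C@@H]2COc3cc(OCOC)c(CC=C(C)C)c(OCOC)c3[C@@H]2O)ccc1OCOC
F3 | step 8 | 2-(hydroxymethyl)-3,5-bis(methoxymethoxy)-4-(3-methylbut-2-en-1-yl)phenol | OCc1c(O)cc(OCOC)c(CC=C(C)C)c1OCOC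
F4 | step 8 | 2-[2-(hydroxymethyl)-3,5-bis(methoxymethoxy)-4-(3-methylbut-2-en-1-yl)phenoxy]-1-[4-(methoxymethoxy)-3-(3-methylbut-2-en-1-yl)phenyl]ethan-1-one | OCc1c(OCC(=O)c2ccc(OCOC)c(CC=C(C)C)c2)cc(OCOC)c(CC=C(C)C)c1OCOC
F5 | step 8 | N'-{2-[2-(hydroxymethyl)-3,5-bis(methoxymethoxy)-4-(3-methylbut-2-en-1-yl)phenoxy]-1-[4-(methoxymethoxy)-3-(3-methylbut-2-en-1-yl)phenyl]ethylidene}-2-(trifluoromethyl)benzenesulfonohydrazide | OCc1c(OCC(=NNS(=O)(=O)c2ccccc2C(F)(F)F)c2ccc(OCOC)c(CC=C(C)C)c2)cc(OCOC)c(CC=C(C)C)c1OCOC
F6 | step 10 | 5,7-dihydroxy-3-[4-hydroxy-3-(3-methylbut-2-en-1-yl)phenyl]-6-(3-methylbut-2-en-1-yl)-2,3-dihydro-4H-chromen-4-one (racemic) | CC(C)=CCc1cc(C2COc3cc(O)c(CC=C(C)C)c(O)c3C2=O)ccc1O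
F7 | step 10 | 6-(3-methylbut-2-en-1-yl)-3-[3-(3-methylbut-2-en-1-yl)-4-(trimethylsilyloxy)phenyl]-4,5,7-tris(trimethylsilyloxy)-2H-chromene | CC(C)=CCc1cc(C2=C(O[Si](C)(C)C)c3c(O[Si](C)(C)C)c(CC=C(C)C)c(O[Si](C)(C)C)cc3OC2)ccc1O[Si](C)(C)C
F8 | step 10 | (3R)-6-(3-methylbut-2-en-1-yl)-3-[3-(3-methylbut-2-en-1-yl)-4-(trimethylsilyloxy)phenyl]-5,7-bis(trimethylsilyloxy)-2,3-dihydro-4H-chromen-4-one | CC(C)=CCc1cc([C@@H]2COc3cc(O[Si](C)(C)C)c(CC=C(C)C)c(O[Si](C)(C)C)c3C2=O)ccc1O[Si](C)(C)C
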